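## Structural features

The target is an isoflavone in which a 5,7-dihydroxy-4H-chromen-4-one (rings A and C) is bonded through C3 to C1' of a pentasubstituted benzene ring B. Going round ring B from C1', the substituents are a hydroxyl at C2', a 3-hydroxy-3-methylbutyl chain at C3' and methoxyls at C4' and C5', so that only C6' carries hydrogen. The molecule has no stereocentre and no stereogenic double bond, so the task is one of regiochemistry and functional-group tolerance. Three parts are fragile: the tertiary alcohol, which under acid dehydrates or closes onto the C2' hydroxyl to a 2,2-dimethylchroman; the pyranone ring C, which is opened by hard nucleophiles or hot aqueous base and can be over-reduced at C2=C3; and the electron-rich ring B, which oxidises towards a quinone once its phenol is free. Ring A with a handle at C3 is routine from a phloroglucinol-derived acetophenone, and the C3–C1' bond is a standard sp2–sp2 coupling. The real difficulty is the contiguous oxygen/carbon/oxygen/oxygen array C2'–C5' of ring B, in which the carbon chain must sit between the C2' oxygen and the C4' methoxyl. The key step exploits two features of this array: the C2' oxygen and the C3' carbon are ortho neighbours next to the C4' methoxyl, which is the pattern left when a 3-alkoxyaryne takes up an O–C unit, and the path O–C2'–C3'–CH2–CH2–C(OH)Me2 is a ring-opened 3,4-dihydrocoumarin whose lactone carbonyl carbon becomes the carbinol carbon.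

## Logic of the disconnections

28 to 27: the three O–CH2Ph bonds are cut. The phenols must be masked for the coupling, and benzyl is chosen because it leaves under neutral H2 over Pd/C, without acid (tertiary alcohol) or strong base (ring C). The skeleton is not simplified, but the polar, oxidisable triphenol becomes a robust intermediate. The forward step must stop before the C2=C3 bond is reduced.

27 to 21 and 26: the C3–C1' bond is cut. This divides the molecule into a ring A/C half and a ring B half of similar size, so the route becomes convergent. The forward coupling must join an electron-rich, ortho-alkoxy boronate to a base-sensitive 3-iodochromone under mild base, with the tertiary alcohol left free.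

26 to 25, then to 23 and 24, then to 22: in 26 the O1–C2 and C3–I bonds are cut, in 25 the bond between the acetyl carbon and the one-carbon unit of 24, and in 23 two O–benzyl bonds. This reduces the chromone to 22 in three routine steps. The only demand is that 22 is benzylated at two of its three hydroxyls, which the hydrogen bond of the third to the carbonyl favours.

21 to 20, 19 and 18: the C1'–B, O–benzyl and C1'–I bonds are cut in turn. The halogen is introduced while the C2' phenol is free, because the phenol is then the strongest director and C1' is its only open ortho position. The forward iodination must be ortho-selective and acid-free.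

18 to 15 and 16: the two C–CH3 bonds at the carbinol carbon are cut, and both methyl groups are traced to 16, of which two equivalents are incorporated. This shows that the C2' phenol and the tertiary alcohol are both contained in one lactone, so neither needs a protecting group up to this point. The forward step needs an excess of 16 and a mild quench that does not cyclise the product to a chroman.

15 to 14: the C3–C4 double bond of the lactone ring is restored (a change of oxidation level only). This is done because 14 is the direct product of the three-component coupling. The forward step must hydrogenate that alkene without opening the aryl ester.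

14 to 7, 8 and 9 (key disconnection): four bonds are cut. These are the aryl C–O bond at C2', the aryl C–C bond at C3', the C3–C4 bond of the lactone ring and the O–acyl bond. A 1,2,3,4-tetrasubstituted bicycle is reduced to 7, a one-carbon/one-oxygen unit (8) and a two-carbon unit (9). The forward step requires that 8 adds to 10 with its oxygen at the carbon remote from the neighbouring methoxyl, and that 9 captures 12 at carbon.

7 to 5, 2 and 1: the O–S bond, the C–Si bond and the carbamate C–O bond are cut. The silyl group has to sit between the two oxygen substituents, a position that electrophilic substitution does not reach but directed ortho-metalation does. The forward lithiation must occur at the doubly flanked carbon, and the carbamate must then come off under conditions that leave the aryl–silicon bond intact.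

## Other disconnections considered

Alternative 1: The cut runs through ring B: C5'–C6', C1'–C2' and C2'–C3' are broken. The pieces are the pentacarbonylchromium methoxycarbene complex A1 (carbene carbon = C5', alkenyl carbons = C4' and C3' with the silyl-protected chain), the terminal alkyne A2 (C1' and C6', already bonded to C3 of ring C) and one CO ligand (C2'). A2 would come from 26 in two steps by Sonogashira coupling and desilylation. Forward, a Dötz benzannulation (alkyne insertion, CO insertion to a vinylketene, 6π-electrocyclisation, tautomerisation) would give A3. The C2' hydroxyl would be free and para to the C5' methoxyl, as this reaction requires, and the usual preference of terminal alkynes would put the chromone next to the new hydroxyl.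
- In favour: it is the most convergent of the four plans. It needs no halogenation of ring B, no borylation and no biaryl cross-coupling. After the key step only desilylation and hydrogenolysis would remain, which is better than the chosen plan.
- Against: A1 is an unusually electron-rich carbene with a methoxyl on the alkenyl carbon next to the carbene centre. Its preparation would need a geometrically defined lithiated enol ether, stoichiometric Cr(CO)6 and a hard methylating agent. A2 is an electron-poor, ynone-type alkyne with a Michael-acceptor carbon at C2, a class in which benzannulation is prone to divert to furans, cyclobutenones and indenes. The free para-methoxyphenol of A3 could oxidise during demetalation. The tertiary alcohol needs a silyl group that the chosen plan does without.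
- Comparison: both plans fix the ring B pattern by an intrinsic rule (CO-derived carbon para to the carbene carbon there, heteroatom remote from the alkoxy group on an aryne here). The alternative is equal or better in convergence and in longest linear sequence. The chosen plan avoids a stoichiometric toxic metal, and its partners 7, 8 and 9 are each easier to secure than A1.

Alternative 2: Ring B is cut at C1'–C2' after being traced back to a four-membered ring. The phenol A7 is 18 with its tertiary alcohol silylated. It would come from cyclobutenone A6, in which the carbonyl carbon is C2', the ring alkene is C3'/C4', the quaternary methoxy carbon is C5' and the vinyl group is C6'/C1'. Forward, heating A6 would open it by a 4π-electrocyclic process to a dienylketene, and 6π-electrocyclisation would form C1'–C2' and give A7 after tautomerisation. A6 would be assembled from dimethyl squarate A4 in three stages: addition of the organolithium form of the protected side chain with acid-induced rearrangement to the cyclobutenedione A5, addition of CH2=CHMgBr to the more ketone-like carbonyl of A5, and O-methylation.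
- In favour: the place of every substituent follows from the order of the additions, so no aryne regiochemistry and no directed metalation are involved. The key step needs no reagent. The step count to the ring B phenol (about four from A4 plus two or three for the side-chain halide) equals the six steps from 1 to 18. In predictability of the substitution pattern it is at least the equal of the chosen plan.
- Against: O-methylation of a strained tertiary cyclobutenol competes with ring opening. The chain must be brought in as a silyl-protected organolithium and deprotected later. Squaric esters such as A4 are costly. The alternative ends where step 6 ends, so iodination, benzylation, borylation, coupling and hydrogenolysis would remain unchanged.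
- Comparison: both key steps are cascades under inherent regiocontrol. The chosen plan builds the chain from 8, 9 and 16 with no protecting group and so has the better protecting-group economy. The alternative is equal in step count and better in freedom from organolithium regiochemistry.

Alternative 3: The cut is the C3–C4 bond of ring C. Keto aldehyde A10 would be made by O-alkylation of the ring A salicylaldehyde A8 with the ring B phenacyl bromide A9. A triazolium-derived carbene would turn the aldehyde carbon (future C4) into an acyl anion equivalent that adds to the tethered ketone carbon (future C3). This intramolecular crossed benzoin reaction would close the chromanone A11 as a racemate, and dehydration of its tertiary carbinol would then give the isoflavone.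
- In favour: no palladium, boron or iodochromone is needed, and the halves are joined by a simple etherification. Aldehyde–ketone benzoin closures to 3-hydroxychroman-4-ones are an established class. An achiral catalyst suffices because the new stereocentre is erased. In freedom from transition metals and from the base-sensitive 26 it is better than the chosen plan.
- Against: the disconnection does not address ring B. Ring B would still have to be built (for example through 18), then acylated at C1' and brominated at the α-carbon in the presence of an electron-rich arene to reach A9. The acceptor ketone of A10 is hindered by the ortho-benzyloxy group and deactivated by three oxygen donors. The doubly ortho-oxygenated aldehyde is a reluctant acyl-anion donor, and base-mediated aldol closure of the α-aryloxy ketone onto the aldehyde would compete. Dehydration of A11 needs acid or an activating agent, so the side-chain alcohol must be silylated and later freed.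
- Comparison: it addresses ring C, which the chosen plan obtains in three routine steps. The umpolung closure is mechanistically more delicate than a Suzuki coupling. It would be some four to five steps longer because of acylation, bromination, silyl protection and removal, and dehydration.

Key step: step 4

Remark on the chemistry: the target has no stereocentre. Ring B is numbered C1' (bonded to C3), C2' (hydroxyl), C3' (chain), C4' and C5' (methoxyls), C6' (hydrogen), and this mapping is used for every intermediate.

## Route

Step 1
Reactants: 1 3,4-dimethoxyphenol
Product: 2 3,4-dimethoxyphenyl N-isopropylcarbamate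
Conditions: i-PrNCO (1.2 equiv), Et3N (0.2 equiv), CH2Cl2, rt
Reagents that add atoms: isopropyl isocyanate, CC(C)N=C=O
Why: Amine-catalysed addition of the phenol O–H across the isocyanate (carbamoylation). The secondary carbamate is a strong ortho-directing group once N-silylated, and its N–H later allows cleavage under mild base.

Step 2
Reactants: 2 3,4-dimethoxyphenyl N-isopropylcarbamate
Product: 5 3,4-dimethoxy-2-(trimethylsilyl)phenyl N-isopropylcarbamate, via N-silyl carbamate 3 (not isolated), via N-silyl C-silyl carbamate 4 (not isolated)
Conditions: TBSOTf (1.1 equiv), TMEDA, Et2O, 0 °C to rt; then n-BuLi (2.0 equiv), TMEDA, −78 °C; TMSCl, −78 °C to rt; aq. NaHSO4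
Reagents that add atoms: chlorotrimethylsilane, C[Si](C)(C)Cl; tert-butyldimethylsilyl trifluoromethanesulfonate, CC(C)(C)[Si](C)(C)OS(=O)(=O)C(F)(F)F (its silyl group is carried by 3 and 4 only)
Why: Directed ortho-metalation: in situ N-silylation removes the acidic N–H, and n-BuLi then takes the ring proton flanked by the carbamate and the 3-methoxyl (cooperating 1,3-directing groups). TMSCl quenches at carbon and the N-silyl group falls off in the acidic work-up. The low temperature suppresses the anionic ortho-Fries shift.

Step 3
Reactants: 5 3,4-dimethoxy-2-(trimethylsilyl)phenyl N-isopropylcarbamate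
Product: 7 3,4-dimethoxy-2-(trimethylsilyl)phenyl trifluoromethanesulfonate, via 3,4-dimethoxy-2-(trimethylsilyl)phenol 6 (not isolated)
Conditions: Et2NH (1.2 equiv), DBU (1.5 equiv), MeCN, 40 °C; then PhNTf2 (1.5 equiv), rt
Reagents that add atoms: N-phenylbis(trifluoromethanesulfonimide), O=S(=O)(N(c1ccccc1)S(=O)(=O)C(F)(F)F)C(F)(F)F
Why: DBU deprotonates the carbamate N–H and E1cB fragmentation releases the phenoxide of 6 and isopropyl isocyanate, which diethylamine scavenges as a urea. The phenoxide is triflated in the same flask. The non-acidic, fluoride-free conditions preserve the aryl–silicon bond.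

Step 4
Reactants: 7 3,4-dimethoxy-2-(trimethylsilyl)phenyl trifluoromethanesulfonate; 8 N,N-dimethylformamide; 9 1-(tert-butyldimethylsilyloxy)-1-methoxyethene
Product: 14 5,6-dimethoxycoumarin, via 3,4-dimethoxybenzyne 10 (not isolated), via aminobenzoxetene 11 (not isolated), via ortho-quinone methide 12 (not isolated), via 4-(dimethylamino)-5,6-dimethoxychroman-2-one 13 (not isolated)
Conditions: CsF (4 equiv), 9 (3 equiv), dry DMF (solvent and reactant), rt to 50 °C
Reagents that add atoms: none
Why: Fluoride removes the trimethylsilyl group of 7 and triflate leaves, giving aryne 10 in a medium that is itself the trapping reagent, so capture by the carbonyl oxygen of 8 should outrun direct reaction of 10 with 9. The oxygen adds to the aryne carbon remote from the adjacent methoxyl, because the developing aryl anion then sits beside that inductively withdrawing group; the anion closes on the iminium carbon to benzoxetene 11 (formal [2+2], 4-exo-trig), which opens by a 4π-electrocyclic process to ortho-quinone methide 12. Ketene silyl acetal 9 adds to the methide carbon of 12 (Mukaiyama–Michael type, also describable as a hetero-[4+2] addition), and the phenoxide oxygen closes on the ester carbon by 6-exo-trig acyl substitution as fluoride takes the silyl group and methoxide leaves, giving amino lactone 13; this is the only ring that remains in the product. E1cB loss of dimethylamine from 13, driven by conjugation with the arene and the lactone carbonyl, gives 14 (the two last events may also occur in the reverse order). The closest known reaction type is the three-component coupling of arynes, formamides and carbon nucleophiles (1,3-dicarbonyls, ester enolates, substituted ketene silyl acetals) to coumarins and chromenes, and the acetate-derived acetal lies within that class. The stereocentres of 11 and 13 are transient and racemic, and none remains in 14. The step needs regioselectivity in the first addition, which the methoxyl next to the triple bond secures, and chemoselectivity of 10 for 8 over 9, which the use of 8 as solvent secures.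

Step 5
Reactants: 14 5,6-dimethoxycoumarin
Product: 15 5,6-dimethoxychroman-2-one
Conditions: H2 (1 atm), 10% Pd/C, EtOAc, rt
Reagents that add atoms: none
Why: Heterogeneous hydrogenation of the conjugated C3=C4 bond of a coumarin. The arene and its ethers are untouched, and the non-nucleophilic solvent avoids alcoholysis of the aryl ester.

Step 6
Reactants: 15 5,6-dimethoxychroman-2-one; 16 methylmagnesium bromide
Product: 18 2-(3-hydroxy-3-methylbutyl)-3,4-dimethoxyphenol, via methyl ketone 17 (not isolated)
Conditions: MeMgBr (4 equiv), THF, 0 °C to rt; sat. aq. NH4Cl
Reagents that add atoms: methylmagnesium bromide, C[Mg]Br (a second equivalent; the first is reactant 16)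
Why: Double Grignard addition to an aryl lactone: the first equivalent of 16 adds to the lactone carbonyl and expels the phenoxide to give ketone 17, which is more electrophilic than the lactone and takes the second methyl group from a further equivalent of the same reagent. The excess covers the two additions and adventitious quenching, and the weakly acidic work-up avoids cyclodehydration to the 2,2-dimethylchroman.

Step 7
Reactants: 18 2-(3-hydroxy-3-methylbutyl)-3,4-dimethoxyphenol
Product: 19 2-(3-hydroxy-3-methylbutyl)-6-iodo-3,4-dimethoxyphenol
Conditions: NIS (1.0 equiv), DMF, 0 °C, dark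
Reagents that add atoms: N-iodosuccinimide, O=C1CCC(=O)N1I
Why: Electrophilic aromatic iodination. The hydroxyl is the strongest donor, its para position is blocked, and its one open ortho position (the future C1') is also para to the 3-methoxyl, whereas the other free position is meta to the hydroxyl. Acid-free conditions protect the tertiary alcohol.

Step 8
Reactants: 19 2-(3-hydroxy-3-methylbutyl)-6-iodo-3,4-dimethoxyphenol
Product: 20 4-[2-(benzyloxy)-3-iodo-5,6-dimethoxyphenyl]-2-methylbutan-2-ol
Conditions: BnBr (1.2 equiv), K2CO3, DMF, 50 °C
Reagents that add atoms: benzyl bromide, BrCc1ccccc1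
Why: Williamson etherification. Carbonate deprotonates only the phenol, so the tertiary alcohol stays free. Benzyl is chosen so that all three phenol protections fall in one final hydrogenolysis.

Step 9
Reactants: 20 4-[2-(benzyloxy)-3-iodo-5,6-dimethoxyphenyl]-2-methylbutan-2-ol
Product: 21 4-[2-(benzyloxy)-5,6-dimethoxy-3-(4,4,5,5-tetramethyl-1,3,2-dioxaborolan-2-yl)phenyl]-2-methylbutan-2-ol
Conditions: B2pin2 (1.3 equiv), Pd(dppf)Cl2 (5 mol %), KOAc (3 equiv), 1,4-dioxane, 85 °C
Reagents that add atoms: bis(pinacolato)diboron, CC1(C)OB(OC1(C)C)B1OC(C)(C)C(C)(C)O1
Why: Miyaura borylation of an aryl iodide. The weak acetate base prevents homocoupling, and the free tertiary alcohol and the benzyl ether are inert.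

Step 10
Reactants: 22 2,4,6-trihydroxyacetophenone
Product: 23 1-[2,4-bis(benzyloxy)-6-hydroxyphenyl]ethan-1-one
Conditions: BnBr (2.1 equiv), K2CO3, DMF, rt to 60 °C
Reagents that add atoms: benzyl bromide, BrCc1ccccc1 (two equivalents are incorporated)
Why: Williamson etherification limited to two hydroxyls. The third stays as the phenol hydrogen-bonded to the ketone carbonyl, which is the least acidic and least nucleophilic site. That hydroxyl is needed for the later ring closure.

Step 11
Reactants: 23 1-[2,4-bis(benzyloxy)-6-hydroxyphenyl]ethan-1-one; 24 N,N-dimethylformamide dimethyl acetal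
Product: 25 (E)-1-[2,4-bis(benzyloxy)-6-hydroxyphenyl]-3-(dimethylamino)prop-2-en-1-one
Conditions: 24 (3 equiv), toluene, 95 °C
Reagents that add atoms: none
Why: Condensation of the acetyl methyl group with the amide acetal (enaminone formation), with loss of two molecules of methanol. The E geometry of the push-pull alkene is the thermodynamic one.

Step 12
Reactants: 25 (E)-1-[2,4-bis(benzyloxy)-6-hydroxyphenyl]-3-(dimethylamino)prop-2-en-1-one
Product: 26 5,7-bis(benzyloxy)-3-iodo-4H-chromen-4-one
Conditions: I2 (1.5 equiv), MeOH/CH2Cl2, rt; aq. Na2S2O3, NaHCO3
Reagents that add atoms: iodine, II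
Why: Iodine attacks the nucleophilic α-carbon of the enaminone, the ortho-hydroxyl adds to the resulting iminium carbon (6-exo-trig) and dimethylamine is expelled. This is the established enaminone iodocyclisation to 3-iodochromones.

Step 13
Reactants: 21 4-[2-(benzyloxy)-5,6-dimethoxy-3-(4,4,5,5-tetramethyl-1,3,2-dioxaborolan-2-yl)phenyl]-2-methylbutan-2-ol; 26 5,7-bis(benzyloxy)-3-iodo-4H-chromen-4-one
Product: 27 5,7-bis(benzyloxy)-3-[2-(benzyloxy)-3-(3-hydroxy-3-methylbutyl)-4,5-dimethoxyphenyl]-4H-chromen-4-one
Conditions: Pd(dppf)Cl2 (5 mol %), 2 M aq. Na2CO3, DME, 80 °C
Reagents that add atoms: none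
Why: Suzuki–Miyaura coupling of a 3-iodochromone (a vinylogous acyl iodide, fast in oxidative addition) with an arylboronate; this is the standard construction of the isoflavone C3–C1' bond. Carbonate is mild enough to spare the pyranone ring.

Step 14
Reactants: 27 5,7-bis(benzyloxy)-3-[2-(benzyloxy)-3-(3-hydroxy-3-methylbutyl)-4,5-dimethoxyphenyl]-4H-chromen-4-one
Product: 28 5,7-dihydroxy-3-[2-hydroxy-3-(3-hydroxy-3-methylbutyl)-4,5-dimethoxyphenyl]-4H-chromen-4-one (CNP0192638.0)
Conditions: H2 (1 atm), 10% Pd/C, EtOAc/MeOH, rt, stopped at complete debenzylation
Reagents that add atoms: none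
Why: Hydrogenolysis of three aryl benzyl ethers under neutral conditions. The tertiary alcohol is not benzylic and survives, and the vinylogous-ester C2=C3 bond of the isoflavone should be reduced much more slowly than the O–benzyl bonds are cleaved.

## Compound list

1 | 3,4-dimethoxyphenol | COc1ccc(O)cc1OC | starting material
2 | 3,4-dimethoxyphenyl N-isopropylcarbamate | COc1ccc(OC(=O)NC(C)C)cc1OC | intermediate
3 | 3,4-dimethoxyphenyl N-(tert-butyldimethylsilyl)-N-isopropylcarbamate | COc1ccc(OC(=O)N(C(C)C)[Si](C)(C)C(C)(C)C)cc1OC | intermediate
4 | 3,4-dimethoxy-2-(trimethylsilyl)phenyl N-(tert-butyldimethylsilyl)-N-isopropylcarbamate | COc1ccc(OC(=O)N(C(C)C)[Si](C)(C)C(C)(C)C)c([Si](C)(C)C)c1OC | intermediate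
5 | 3,4-dimethoxy-2-(trimethylsilyl)phenyl N-isopropylcarbamate | COc1ccc(OC(=O)NC(C)C)c([Si](C)(C)C)c1OC | intermediate
6 | 3,4-dimethoxy-2-(trimethylsilyl)phenol | COc1ccc(O)c([Si](C)(C)C)c1OC | intermediate
7 | 3,4-dimethoxy-2-(trimethylsilyl)phenyl trifluoromethanesulfonate | COc1ccc(OS(=O)(=O)C(F)(F)F)c([Si](C)(C)C)c1OC | intermediate
8 | N,N-dimethylformamide | CN(C)C=O | starting material
9 | 1-(tert-butyldimethylsilyloxy)-1-methoxyethene | C=C(OC)O[Si](C)(C)C(C)(C)C | starting material
10 | 3,4-dimethoxybenzyne | COC1=C(OC)C#CC=C1 | intermediate
11 | 2-(dimethylamino)-3,4-dimethoxy-2H-benzoxete (racemic) | COc1ccc2OC(N(C)C)c2c1OC | intermediate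
12 | 6-[(dimethylamino)methylidene]-4,5-dimethoxycyclohexa-2,4-dien-1-one | COC1=C(OC)C(=CN(C)C)C(=O)C=C1 | intermediate
13 | 4-(dimethylamino)-5,6-dimethoxychroman-2-one (racemic) | COc1ccc2OC(=O)CC(N(C)C)c2c1OC | intermediate
14 | 5,6-dimethoxycoumarin | COc1ccc2oc(=O)ccc2c1OC | intermediate
15 | 5,6-dimethoxychroman-2-one | COc1ccc2OC(=O)CCc2c1OC | intermediate
16 | methylmagnesium bromide | C[Mg]Br | starting material
17 | 4-(6-hydroxy-2,3-dimethoxyphenyl)butan-2-one (present as its magnesium phenoxide) | COc1ccc(O)c(CCC(C)=O)c1OC | intermediate
18 | 2-(3-hydroxy-3-methylbutyl)-3,4-dimethoxyphenol | COc1ccc(O)c(CCC(C)(C)O)c1OC | intermediate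
19 | 2-(3-hydroxy-3-methylbutyl)-6-iodo-3,4-dimethoxyphenol | COc1cc(I)c(O)c(CCC(C)(C)O)c1OC | intermediate
20 | 4-[2-(benzyloxy)-3-iodo-5,6-dimethoxyphenyl]-2-methylbutan-2-ol | COc1cc(I)c(OCc2ccccc2)c(CCC(C)(C)O)c1OC | intermediate
21 | 4-[2-(benzyloxy)-5,6-dimethoxy-3-(4,4,5,5-tetramethyl-1,3,2-dioxaborolan-2-yl)phenyl]-2-methylbutan-2-ol | COc1cc(B2OC(C)(C)C(C)(C)O2)c(OCc2ccccc2)c(CCC(C)(C)O)c1OC | intermediate
22 | 2,4,6-trihydroxyacetophenone | CC(=O)c1c(O)cc(O)cc1O | starting material
23 | 1-[2,4-bis(benzyloxy)-6-hydroxyphenyl]ethan-1-one | CC(=O)c1c(O)cc(OCc2ccccc2)cc1OCc1ccccc1 | intermediate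
24 | N,N-dimethylformamide dimethyl acetal | COC(OC)N(C)C | starting material
25 | (E)-1-[2,4-bis(benzyloxy)-6-hydroxyphenyl]-3-(dimethylamino)prop-2-en-1-one | CN(C)/C=C/C(=O)c1c(O)cc(OCc2ccccc2)cc1OCc1ccccc1 | intermediate
26 | 5,7-bis(benzyloxy)-3-iodo-4H-chromen-4-one | O=c1c(I)coc2cc(OCc3ccccc3)cc(OCc3ccccc3)c12 | intermediate
27 | 5,7-bis(benzyloxy)-3-[2-(benzyloxy)-3-(3-hydroxy-3-methylbutyl)-4,5-dimethoxyphenyl]-4H-chromen-4-one | COc1cc(-c2coc3cc(OCc4ccccc4)cc(OCc4ccccc4)c3c2=O)c(OCc2ccccc2)c(CCC(C)(C)O)c1OC | intermediate
28 | 5,7-dihydroxy-3-[2-hydroxy-3-(3-hydroxy-3-methylbutyl)-4,5-dimethoxyphenyl]-4H-chromen-4-one (CNP0192638.0) | COc1cc(-c2coc3cc(O)cc(O)c3c2=O)c(O)c(CCC(C)(C)O)c1OC | target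

## Step count and least certain steps

Total: 14 steps. Longest linear sequence: 11 steps (steps 1 to 9, 13 and 14, from 1). The ring A branch is three steps (10 to 12).

Step 4 (key step). The most likely failure is that fluoride desilylates 9 faster than 12 is formed. The free ester enolate would then be protonated or would self-condense, 12 would find no carbon nucleophile, and it would be hydrolysed at work-up. Less likely is partial loss of regiocontrol in the addition of 8 to 10. The fallback separates the insertion from the C–C bond formation and sets out from 7. Aryne generation in DMF alone (CsF, DMF, rt), followed by aqueous quench of the methide, should give 6-hydroxy-2,3-dimethoxybenzaldehyde F1. Wittig olefination of F1 with Ph3P=CHCO2Me (toluene, rt to 60 °C) should give methyl (E)-3-(6-hydroxy-2,3-dimethoxyphenyl)prop-2-enoate F2, and hydrogenation (H2, 10% Pd/C, EtOAc) should give methyl 3-(6-hydroxy-2,3-dimethoxyphenyl)propanoate F3. Treatment of F3 with 16 (5 equiv, THF, 0 °C to rt), which delivers two methyl groups to the ester carbon, would give 18, where the fallback rejoins the route, bypassing 14 and 15.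

Step 2. The most likely failure is incomplete N-silylation. The lithium amide of the carbamate would then fragment to phenoxide and isocyanate instead of directing metalation. Carbamoyl migration to the ring on warming is a second risk. The fallback uses a tertiary carbamate with no N–H and sets out from 1. ClCONEt2, K2CO3 in MeCN at reflux should give 3,4-dimethoxyphenyl N,N-diethylcarbamate F4. s-BuLi, TMEDA in THF at −78 °C, then TMSCl, should give 3,4-dimethoxy-2-(trimethylsilyl)phenyl N,N-diethylcarbamate F5. Reductive cleavage of F5 with LiAlH4 (THF, 0 °C to rt) would release 6, here isolated. The fallback rejoins at 6, which is triflated as in the second stage of step 3 to give 7.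

Step 7. The most likely failure is oxidation of the electron-rich para-alkoxyphenol by the electrophilic iodine source, or iodination at the other free position and over-iodination. The fallback places the iodine by deprotonation instead of electrophilic substitution and sets out from 18. ClCONEt2, K2CO3 in MeCN should carbamoylate only the phenol and give 2-(3-hydroxy-3-methylbutyl)-3,4-dimethoxyphenyl N,N-diethylcarbamate F6. s-BuLi (2.2 equiv, the first for the alcohol), TMEDA in THF at −78 °C, then I2, should metalate the only open position ortho to the carbamate and give 2-(3-hydroxy-3-methylbutyl)-6-iodo-3,4-dimethoxyphenyl N,N-diethylcarbamate F7. KOH in EtOH at reflux would hydrolyse the carbamate to 19, where the route is rejoined.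

Step 13. The most likely failure is protodeboronation of the electron-rich, ortho-alkoxy boronate, together with hydroxide attack at C2 of 26 and opening of the pyranone ring in hot aqueous base. The fallback is a base-free Negishi coupling that sets out from 20 and bypasses 21. i-PrMgCl·LiCl (2.1 equiv, THF, −15 °C) deprotonates the alcohol and exchanges iodine for magnesium, and ZnCl2 then gives [2-(benzyloxy)-3-(3-chloromagnesiooxy-3-methylbutyl)-4,5-dimethoxyphenyl]zinc chloride F8, which is not isolated. Coupling of F8 with 26 under Pd(PPh3)4 (zerovalent palladium, THF, 50 °C) should give 27, where the route is rejoined.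

Step 14. The most likely failure is reduction of the C2=C3 bond competing with slow cleavage of the hindered 2'-O-benzyl ether, so that over-reduction or incomplete debenzylation results. The fallback removes the benzyl groups before the coupling and sets out from 26 and 21. BCl3 (CH2Cl2, −78 to 0 °C) applied to 26, which has no acid-sensitive alcohol, should give 5,7-dihydroxy-3-iodo-4H-chromen-4-one F9. Hydrogenolysis of 21 (H2, 10% Pd/C, EtOAc), which has no reducible alkene, should give 2-(3-hydroxy-3-methylbutyl)-3,4-dimethoxy-6-(4,4,5,5-tetramethyl-1,3,2-dioxaborolan-2-yl)phenol F10. Suzuki–Miyaura coupling of F9 and F10 with unprotected phenols (Pd(OAc)2, SPhos, K3PO4, dioxane/H2O, 60 °C) would give 28 directly, where the route is rejoined.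

## Further compounds

F1 | step 4 | 6-hydroxy-2,3-dimethoxybenzaldehyde | COc1ccc(O)c(C=O)c1OC
F2 | step 4 | methyl (E)-3-(6-hydroxy-2,3-dimethoxyphenyl)prop-2-enoate | COC(=O)/C=C/c1c(O)ccc(OC)c1OC
F3 | step 4 | methyl 3-(6-hydroxy-2,3-dimethoxyphenyl)propanoate | COC(=O)CCc1c(O)ccc(OC)c1OC
F4 | step 2 | 3,4-dimethoxyphenyl N,N-diethylcarbamate | CCN(CC)C(=O)Oc1ccc(OC)c(OC)c1
F5 | step 2 | 3,4-dimethoxy-2-(trimethylsilyl)phenyl N,N-diethylcarbamate | CCN(CC)C(=O)Oc1ccc(OC)c(OC)c1[Si](C)(C)C
F6 | step 7 | 2-(3-hydroxy-3-methylbutyl)-3,4-dimethoxyphenyl N,N-diethylcarbamate | CCN(CC)C(=O)Oc1ccc(OC)c(OC)c1CCC(C)(C)O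
F7 | step 7 | 2-(3-hydroxy-3-methylbutyl)-6-iodo-3,4-dimethoxyphenyl N,N-diethylcarbamate | CCN(CC)C(=O)Oc1c(I)cc(OC)c(OC)c1CCC(C)(C)O
F8 | step 13 | [2-(benzyloxy)-3-(3-chloromagnesiooxy-3-methylbutyl)-4,5-dimethoxyphenyl]zinc chloride | COc1cc([Zn]Cl)c(OCc2ccccc2)c(CCC(C)(C)O[Mg]Cl)c1OC
F9 | step 14 | 5,7-dihydroxy-3-iodo-4H-chromen-4-one | O=c1c(I)coc2cc(O)cc(O)c12
F10 | step 14 | 2-(3-hydroxy-3-methylbutyl)-3,4-dimethoxy-6-(4,4,5,5-tetramethyl-1,3,2-dioxaborolan-2-yl)phenol | COc1cc(B2OC(C)(C)C(C)(C)O2)c(O)c(CCC(C)(C)O)c1OC
A1 | alternative 1 | pentacarbonyl[(2Z)-1,2-dimethoxy-6-methyl-6-(triethylsilyloxy)hept-2-en-1-ylidene]chromium | COC(=[Cr](=C=O)(=C=O)(=C=O)(=C=O)=C=O)/C(OC)=C/CCC(C)(C)O[Si](CC)(CC)CC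
A2 | alternative 1 | 5,7-bis(benzyloxy)-3-ethynyl-4H-chromen-4-one | C#Cc1coc2cc(OCc3ccccc3)cc(OCc3ccccc3)c2c1=O
A3 | alternative 1 | 5,7-bis(benzyloxy)-2'-hydroxy-4',5'-dimethoxy-3'-(3-methyl-3-triethylsilyloxybutyl)isoflavone | COc1cc(-c2coc3cc(OCc4ccccc4)cc(OCc4ccccc4)c3c2=O)c(O)c(CCC(C)(C)O[Si](CC)(CC)CC)c1OC
A4 | alternative 2 | dimethyl squarate (3,4-dimethoxycyclobut-3-ene-1,2-dione) | COC1=C(OC)C(=O)C1=O
A5 | alternative 2 | 3-methoxy-4-[3-methyl-3-(triethylsilyloxy)butyl]cyclobut-3-ene-1,2-dione | COC1=C(CCC(C)(C)O[Si](CC)(CC)CC)C(=O)C1=O
A6 | alternative 2 | 3,4-dimethoxy-2-[3-methyl-3-(triethylsilyloxy)butyl]-4-vinylcyclobut-2-en-1-one (racemic) | C=CC1(OC)C(OC)=C(CCC(C)(C)O[Si](CC)(CC)CC)C1=O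
A7 | alternative 2 | 3,4-dimethoxy-2-(3-methyl-3-triethylsilyloxybutyl)phenol | COc1ccc(O)c(CCC(C)(C)O[Si](CC)(CC)CC)c1OC
A8 | alternative 3 | 2,4-bis(benzyloxy)-6-hydroxybenzaldehyde | O=Cc1c(O)cc(OCc2ccccc2)cc1OCc1ccccc1
A9 | alternative 3 | 1-[2-(benzyloxy)-4,5-dimethoxy-3-(3-methyl-3-triethylsilyloxybutyl)phenyl]-2-bromoethan-1-one | BrCC(=O)c1cc(OC)c(OC)c(CCC(C)(C)O[Si](CC)(CC)CC)c1OCc1ccccc1
A10 | alternative 3 | 2,4-bis(benzyloxy)-6-{2-[2-(benzyloxy)-4,5-dimethoxy-3-(3-methyl-3-triethylsilyloxybutyl)phenyl]-2-oxoethoxy}benzaldehyde | O=Cc1c(OCc2ccccc2)cc(OCc2ccccc2)cc1OCC(=O)c1cc(OC)c(OC)c(CCC(C)(C)O[Si](CC)(CC)CC)c1OCc1ccccc1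
A11 | alternative 3 | 5,7-bis(benzyloxy)-3-[2-(benzyloxy)-4,5-dimethoxy-3-(3-methyl-3-triethylsilyloxybutyl)phenyl]-3-hydroxychroman-4-one (racemic) | O=C1c2c(OCc3ccccc3)cc(OCc3ccccc3)cc2OCC1(O)c1cc(OC)c(OC)c(CCC(C)(C)O[Si](CC)(CC)CC)c1OCc1ccccc1
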